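**Retrosynthetic overview**
1. Target 29 ⇐ alcohol 27 ⇐ PMB ether 26. Only the oxidation level at C1 changes, all stereocentres and both alkenes are already in place.
2. Key disconnection, one operation: the O1–C6 ring bond and the C6–C7 bond, so 26 ⇒ open-chain hydroperoxy ketal 23 + alkenylsilane 10. The enabling feature is C6 of the 1,2-dioxane: a fully substituted ring carbon bonded to the peroxide oxygen O1 and carrying the C7=C8 alkenyl group. At the ketone oxidation level it is a peroxyketal carbon that ionizes to a ring peroxycarbenium ion (C6=O1+), which a vinylsilane can attack axially.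
3. 23 ⇐ mesylate 21 (SN2 inversion at C3 by a peroxide) ⇐ ketone 18 ⇐ Evans syn-aldol (C3–C4 bond, both stereocentres) and alkyllithium acylation (C5–C6 bond).
4. 10 ⇐ alkyne 6 by syn-carbocupration, iodination and silylation (C7=C8 geometry) ⇐ Evans alkylation (C10) and Julia–Kocienski olefination (C11=C12).
5. Ring order: the 1,2-dioxane is the only ring of the target and is closed in the key step; the dioxolane is a temporary protecting ring.

Key step: step 17

Remark: 11, the tetrazolyl sulfone of step 4 and 2-methoxyprop-2-yl hydroperoxide are treated as stock reagents (each is one or two routine steps from propane-1,3-diol, 1-phenyl-1H-tetrazole-5-thiol and 2,3-dimethylbut-2-ene/O3/MeOH).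

**Side-chain fragment (steps 1–6)**

Step 1
Reactants: 1 (4S)-4-benzyl-3-butanoyl-1,3-oxazolidin-2-one
Product: 3 (4S)-4-benzyl-3-[(2R)-2-ethylpent-4-ynoyl]-1,3-oxazolidin-2-one, via sodium enolate 2 (not isolated)
Conditions: NaN(SiMe3)2, THF, −78 °C; HC≡CCH2Br, −78 → −40 °C
Reagents that add atoms: 3-bromoprop-1-yne, C#CCBr
Why: Evans asymmetric alkylation: the chelated Z-enolate is alkylated on the face opposite the benzyl group, which sets the future C10 (R).

Step 2
Reactants: 3 (4S)-4-benzyl-3-[(2R)-2-ethylpent-4-ynoyl]-1,3-oxazolidin-2-one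
Product: 4 (2R)-2-ethylpent-4-yn-1-ol
Conditions: LiBH4, MeOH (1 equiv), Et2O, 0 °C
Reagents that add atoms: none
Why: Hydride reduction of the N-acyl oxazolidinone releases the primary alcohol and the auxiliary without touching the alkyne or the α-stereocentre.

Step 3
Reactants: 4 (2R)-2-ethylpent-4-yn-1-ol
Product: 5 (2R)-2-ethylpent-4-ynal
Conditions: Dess–Martin periodinane, CH2Cl2, 0 °C → rt; used crude
Reagents that add atoms: none
Why: Dess–Martin oxidation gives the aldehyde under near-neutral conditions that should not epimerize the α-stereocentre.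

Step 4
Reactants: 5 (2R)-2-ethylpent-4-ynal
Product: 6 (4R,5E)-4-ethyloct-5-en-1-yne
Conditions: sulfone, KN(SiMe3)2, DME, −60 °C; then 5, −60 °C → rt
Reagents that add atoms: 1-phenyl-5-(propylsulfonyl)-1H-tetrazole, CCCS(=O)(=O)c1nnnn1-c1ccccc1
Why: Julia–Kocienski olefination of an α-branched aldehyde with a pre-metalated phenyltetrazolyl sulfone should give the (E)-alkene C11=C12.

Step 5
Reactants: 6 (4R,5E)-4-ethyloct-5-en-1-yne
Product: 8 (1E,4R,5E)-2,4-diethyl-1-iodoocta-1,5-diene, via alkenylcopper 7 (not isolated)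
Conditions: EtMgBr, CuBr·SMe2, Et2O/Me2S, −45 °C; 6, −25 °C; I2, THF, −50 → 0 °C
Reagents that add atoms: ethylmagnesium bromide, CC[Mg]Br; iodine, II
Why: Normant carbocupration adds ethyl and copper syn across the terminal alkyne with ethyl on the internal carbon, and iodinolysis with retention gives the C7=C8 geometry of the target (ethyl cis to iodine).

Step 6
Reactants: 8 (1E,4R,5E)-2,4-diethyl-1-iodoocta-1,5-diene
Product: 10 [(1E,4R,5E)-2,4-diethylocta-1,5-dien-1-yl]trimethylsilane, via alkenyllithium 9 (not isolated)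
Conditions: t-BuLi (2 equiv), Et2O, −78 °C; Me3SiCl, −78 → 0 °C
Reagents that add atoms: chlorotrimethylsilane, C[Si](C)(C)Cl
Why: Iodine–lithium exchange and silylation of the configurationally stable alkenyllithium both proceed with retention of alkene geometry.

**Ring fragment (steps 7–16)**

Step 7
Reactants: 1 (4S)-4-benzyl-3-butanoyl-1,3-oxazolidin-2-one; 11 3-[(4-methoxybenzyl)oxy]propanal
Product: 13 (4S)-4-benzyl-3-{(2S,3R)-2-ethyl-3-hydroxy-5-[(4-methoxybenzyl)oxy]pentanoyl}-1,3-oxazolidin-2-one, via boron enolate 12 (not isolated)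
Conditions: Bu2BOTf, i-Pr2NEt, CH2Cl2, −78 → 0 °C; 11, −78 → 0 °C; pH 7 buffer/MeOH/H2O2
Reagents that add atoms: none
Why: Evans syn-aldol reaction: the Z-boron enolate reacts through a Zimmerman–Traxler chair on the face away from the benzyl group, setting C4 and the C3 carbinol syn to each other.

Step 8
Reactants: 13 syn-aldol adduct
Product: 14 (4S)-4-benzyl-3-{(2S,3R)-3-[(tert-butyldimethylsilyl)oxy]-2-ethyl-5-[(4-methoxybenzyl)oxy]pentanoyl}-1,3-oxazolidin-2-one
Conditions: t-BuMe2SiOTf, 2,6-lutidine, CH2Cl2, 0 °C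
Reagents that add atoms: tert-butyldimethylsilyl triflate, CC(C)(C)[Si](C)(C)OS(=O)(=O)C(F)(F)F
Why: Silyl triflate protection of the secondary alcohol blocks retro-aldol and should survive the later organolithium and ketalization steps.

Step 9
Reactants: 14 silyl ether
Product: 15 (2R,3R)-3-[(tert-butyldimethylsilyl)oxy]-2-ethyl-5-[(4-methoxybenzyl)oxy]pentan-1-ol
Conditions: LiBH4, MeOH (1 equiv), THF, 0 °C
Reagents that add atoms: none
Why: Hydride reduction of the imide turns the acyl carbon into the C5 methylene alcohol and returns the auxiliary.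

Step 10
Reactants: 15 primary alcohol
Product: 16 tert-butyl({(3R,4S)-4-(iodomethyl)-1-[(4-methoxybenzyl)oxy]hexan-3-yl}oxy)dimethylsilane
Conditions: I2, PPh3, imidazole, CH2Cl2, 0 °C → rt
Reagents that add atoms: iodine, II
Why: Appel iodination is an SN2 reaction at the primary carbon and leaves both stereocentres untouched.

Step 11
Reactants: 16 primary iodide
Product: 18 (5R,6R)-6-[(tert-butyldimethylsilyl)oxy]-5-ethyl-8-[(4-methoxybenzyl)oxy]octan-3-one, via alkyllithium 17 (not isolated)
Conditions: t-BuLi (2.1 equiv), Et2O/pentane, −78 °C; EtC(O)N(OMe)Me, −78 → 0 °C; aq. NH4Cl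
Reagents that add atoms: N-methoxy-N-methylpropanamide, CCC(=O)N(C)OC
Why: Iodine–lithium exchange followed by Weinreb ketone synthesis forms the C5–C6 bond and stops at the ethyl ketone because the chelated tetrahedral intermediate does not collapse before quench.

Step 12
Reactants: 18 ethyl ketone
Product: 19 tert-butyl({(3R,4R)-4-ethyl-5-(2-ethyl-1,3-dioxolan-2-yl)-1-[(4-methoxybenzyl)oxy]pentan-3-yl}oxy)dimethylsilane
Conditions: Me3SiOCH2CH2OSiMe3, Me3SiOTf (cat.), CH2Cl2, −78 → −20 °C; pyridine
Reagents that add atoms: 1,2-bis(trimethylsilyloxy)ethane, C[Si](C)(C)OCCO[Si](C)(C)C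
Why: Noyori ketalization masks C6 so that C5 cannot enolize onto the later mesylate and the carbonyl cannot capture the hydroperoxide before the key step.

Step 13
Reactants: 19 dioxolane silyl ether
Product: 20 (3R,4R)-4-ethyl-5-(2-ethyl-1,3-dioxolan-2-yl)-1-[(4-methoxybenzyl)oxy]pentan-3-ol
Conditions: Bu4NF, THF, 0 °C → rt
Reagents that add atoms: none
Why: Fluoride desilylation is orthogonal to the dioxolane and the PMB ether and is basic enough to avoid trans-ketalization onto the freed hydroxyl.

Step 14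
Reactants: 20 secondary alcohol
Product: 21 (3R,4R)-4-ethyl-5-(2-ethyl-1,3-dioxolan-2-yl)-1-[(4-methoxybenzyl)oxy]pentan-3-yl methanesulfonate
Conditions: MsCl, Et3N, CH2Cl2, 0 °C
Reagents that add atoms: methanesulfonyl chloride, CS(=O)(=O)Cl
Why: Sulfonate ester formation with retention activates C3 for displacement.

Step 15
Reactants: 21 mesylate
Product: 22 2-ethyl-2-{(2R,3S)-2-ethyl-5-[(4-methoxybenzyl)oxy]-3-[(2-methoxypropan-2-yl)peroxy]pentyl}-1,3-dioxolane
Conditions: 2-methoxyprop-2-yl hydroperoxide, CsOH·H2O, DMF, 0 °C → rt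
Reagents that add atoms: 2-methoxyprop-2-yl hydroperoxide, COC(C)(C)OO
Why: SN2 displacement of a secondary sulfonate by a peroxide anion (alkylation of a ketal-protected hydroperoxide) inverts C3, turning the syn aldol relationship into the anti (3S,4R) relationship of the target.

Step 16
Reactants: 22 mixed peroxyketal
Product: 23 2-ethyl-2-{(2R,3S)-2-ethyl-3-hydroperoxy-5-[(4-methoxybenzyl)oxy]pentyl}-1,3-dioxolane
Conditions: PPTS (cat.), MeOH, 0 °C
Reagents that add atoms: none
Why: Acid-catalysed methanolysis cleaves the acyclic acetone-derived peroxyketal much faster than the dioxolane of a dialkyl ketone, so the hydroperoxide should be freed while the chain stays open.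

**Key step and end game (steps 17–19)**

Step 17
Reactants: 23 open-chain hydroperoxy dioxolane; 10 alkenylsilane
Product: 26 (3S,4R,6S)-6-[(1E,4R,5E)-2,4-diethylocta-1,5-dien-1-yl]-4,6-diethyl-3-{2-[(4-methoxybenzyl)oxy]ethyl}-1,2-dioxane, via trimethylsilyl peroxide 24 (not isolated), via cyclic peroxyketal 25 (not isolated)
Conditions: MeC(OSiMe3)=NSiMe3, CH2Cl2, 0 °C; 2,6-di-tert-butyl-4-methylpyridine, Me3SiOTf (0.3 equiv), −78 °C; then 10 (1.5 equiv), −78 → −40 °C; Et3N
Reagents that add atoms: none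
Why: Proposed new method: Me3SiOTf opens the dioxolane of silyl peroxide 24 to an open-chain oxocarbenium ion at C6, which the silylperoxy oxygen captures in a 6-exo-trig closure that forms the O1–C6 bond and the 1,2-dioxane ring (peroxyketal 25, both C6 anomers); loss of the second alkoxy group then gives one ring peroxycarbenium ion (C6=O1+), which vinylsilane 10 attacks with its silicon-bearing carbon C7 (β-silyl cation at tertiary C8), and loss of Me3Si+ restores the C7=C8 bond with retention and regenerates Me3SiOTf. The closest known reaction types are the Lewis-acid substitution of 3-alkoxy-1,2-dioxanes and 3-alkoxy-1,2-dioxolanes by allylsilanes and silyl ketene acetals through peroxycarbenium ions, the Me3SiOTf-mediated peroxyketalization of ketals by silyl peroxides, and the ipso-substitution of vinylsilanes by oxocarbenium ions; the vinylsilane as partner and the one-flask sequence are new. The new stereocentre C6 is set by stereoelectronic control: the half-chair cation places the trans C3 and C4 substituents pseudo-equatorial and the nucleophile enters axially through a chair-like transition state, so the alkenyl group ends axial, trans to the C4 ethyl and cis to the C3 chain, with the C6 ethyl equatorial (6S). The step is stereoconvergent because the open-chain form and both anomers of 25 funnel through the same cation. It needs facial selectivity at C6 (secured by the C3/C4 stereocentres), attack by C7 of the vinylsilane and not by the C11=C12 alkene (secured by the β-silicon effect), and retention of the C7=C8 geometry (secured by fast desilylation at low temperature); the hindered pyridine base and prior silylation of the OOH group keep the medium free of protons that would protodesilylate 10.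

Step 18
Reactants: 26 PMB-protected dioxane
Product: 27 2-[(3S,4R,6S)-6-[(1E,4R,5E)-2,4-diethylocta-1,5-dien-1-yl]-4,6-diethyl-1,2-dioxan-3-yl]ethan-1-ol
Conditions: DDQ, CH2Cl2/pH 7 buffer (10:1), 0 °C
Reagents that add atoms: none
Why: Oxidative cleavage of the p-methoxybenzyl ether by DDQ (hydride abstraction, then hydrolysis) should leave the dialkyl peroxide and the isolated alkenes alone.

Step 19
Reactants: 27 primary alcohol
Product: 29 2-[(3S,4R,6S)-6-[(1E,4R,5E)-2,4-diethylocta-1,5-dien-1-yl]-4,6-diethyl-1,2-dioxan-3-yl]acetic acid, via aldehyde 28 (not isolated)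
Conditions: TEMPO (cat.), PhI(OAc)2, MeCN/H2O (1:1), 0 °C → rt
Reagents that add atoms: water, O
Why: TEMPO/PhI(OAc)2 oxidation takes the alcohol through the aldehyde hydrate to the acid under weakly acidic conditions, which avoids base-induced retro-oxa-Michael opening of the β-peroxy carbonyl.

**Compound list**
1 | (4S)-4-benzyl-3-butanoyl-1,3-oxazolidin-2-one | O=C1OC[C@H](Cc2ccccc2)N1C(=O)CCC | starting material
2 | sodium (Z)-enolate of 1 | O=C1OC[C@H](Cc2ccccc2)N1/C([O-])=C/CC.[Na+] | intermediate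
3 | (4S)-4-benzyl-3-[(2R)-2-ethylpent-4-ynoyl]-1,3-oxazolidin-2-one | O=C1OC[C@H](Cc2ccccc2)N1C(=O)[C@H](CC)CC#C | intermediate
4 | (2R)-2-ethylpent-4-yn-1-ol | OC[C@H](CC)CC#C | intermediate
5 | (2R)-2-ethylpent-4-ynal | O=C[C@H](CC)CC#C | intermediate
6 | (4R,5E)-4-ethyloct-5-en-1-yne | CC/C=C/[C@H](CC)CC#C | intermediate
7 | [(1E,4R,5E)-2,4-diethylocta-1,5-dien-1-yl]copper, MgBr2 complex (ethyl cis to copper) | CC/C=C/[C@H](CC)C/C(=C/[Cu])CC | intermediate
8 | (1E,4R,5E)-2,4-diethyl-1-iodoocta-1,5-diene | CC/C=C/[C@H](CC)C/C(=C/I)CC | intermediate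
9 | [(1E,4R,5E)-2,4-diethylocta-1,5-dien-1-yl]lithium | CC/C=C/[C@H](CC)C/C(=C/[Li])CC | intermediate
10 | [(1E,4R,5E)-2,4-diethylocta-1,5-dien-1-yl]trimethylsilane | CC/C=C/[C@H](CC)C/C(=C/[Si](C)(C)C)CC | intermediate
11 | 3-[(4-methoxybenzyl)oxy]propanal | O=CCCOCc1ccc(OC)cc1 | starting material
12 | dibutylboron (Z)-enolate of 1 | O=C1OC[C@H](Cc2ccccc2)N1/C(OB(CCCC)CCCC)=C/CC | intermediate
13 | (4S)-4-benzyl-3-{(2S,3R)-2-ethyl-3-hydroxy-5-[(4-methoxybenzyl)oxy]pentanoyl}-1,3-oxazolidin-2-one | O=C1OC[C@H](Cc2ccccc2)N1C(=O)[C@@H](CC)[C@@H](CCOCc2ccc(OC)cc2)O | intermediate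
14 | (4S)-4-benzyl-3-{(2S,3R)-3-[(tert-butyldimethylsilyl)oxy]-2-ethyl-5-[(4-methoxybenzyl)oxy]pentanoyl}-1,3-oxazolidin-2-one | O=C1OC[C@H](Cc2ccccc2)N1C(=O)[C@@H](CC)[C@@H](CCOCc2ccc(OC)cc2)O[Si](C)(C)C(C)(C)C | intermediate
15 | (2R,3R)-3-[(tert-butyldimethylsilyl)oxy]-2-ethyl-5-[(4-methoxybenzyl)oxy]pentan-1-ol | OC[C@@H](CC)[C@@H](CCOCc1ccc(OC)cc1)O[Si](C)(C)C(C)(C)C | intermediate
16 | tert-butyl({(3R,4S)-4-(iodomethyl)-1-[(4-methoxybenzyl)oxy]hexan-3-yl}oxy)dimethylsilane | IC[C@@H](CC)[C@@H](CCOCc1ccc(OC)cc1)O[Si](C)(C)C(C)(C)C | intermediate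
17 | primary alkyllithium from 16 (Li in place of I) | [Li]C[C@@H](CC)[C@@H](CCOCc1ccc(OC)cc1)O[Si](C)(C)C(C)(C)C | intermediate
18 | (5R,6R)-6-[(tert-butyldimethylsilyl)oxy]-5-ethyl-8-[(4-methoxybenzyl)oxy]octan-3-one | CCC(=O)C[C@@H](CC)[C@@H](CCOCc1ccc(OC)cc1)O[Si](C)(C)C(C)(C)C | intermediate
19 | tert-butyl({(3R,4R)-4-ethyl-5-(2-ethyl-1,3-dioxolan-2-yl)-1-[(4-methoxybenzyl)oxy]pentan-3-yl}oxy)dimethylsilane | CCC1(OCCO1)C[C@@H](CC)[C@@H](CCOCc1ccc(OC)cc1)O[Si](C)(C)C(C)(C)C | intermediate
20 | (3R,4R)-4-ethyl-5-(2-ethyl-1,3-dioxolan-2-yl)-1-[(4-methoxybenzyl)oxy]pentan-3-ol | CCC1(OCCO1)C[C@@H](CC)[C@@H](CCOCc1ccc(OC)cc1)O | intermediate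
21 | (3R,4R)-4-ethyl-5-(2-ethyl-1,3-dioxolan-2-yl)-1-[(4-methoxybenzyl)oxy]pentan-3-yl methanesulfonate | CCC1(OCCO1)C[C@@H](CC)[C@@H](CCOCc1ccc(OC)cc1)OS(C)(=O)=O | intermediate
22 | 2-ethyl-2-{(2R,3S)-2-ethyl-5-[(4-methoxybenzyl)oxy]-3-[(2-methoxypropan-2-yl)peroxy]pentyl}-1,3-dioxolane | CCC1(OCCO1)C[C@@H](CC)[C@H](CCOCc1ccc(OC)cc1)OOC(C)(C)OC | intermediate
23 | 2-ethyl-2-{(2R,3S)-2-ethyl-3-hydroperoxy-5-[(4-methoxybenzyl)oxy]pentyl}-1,3-dioxolane | CCC1(OCCO1)C[C@@H](CC)[C@H](CCOCc1ccc(OC)cc1)OO | intermediate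
24 | trimethylsilyl peroxide of 23 | CCC1(OCCO1)C[C@@H](CC)[C@H](CCOCc1ccc(OC)cc1)OO[Si](C)(C)C | intermediate
25 | (3S,4R)-4,6-diethyl-3-{2-[(4-methoxybenzyl)oxy]ethyl}-6-[2-(trimethylsilyloxy)ethoxy]-1,2-dioxane, both C6 epimers | CCC1(OCCO[Si](C)(C)C)C[C@@H](CC)[C@H](CCOCc2ccc(OC)cc2)OO1 | intermediate
26 | (3S,4R,6S)-6-[(1E,4R,5E)-2,4-diethylocta-1,5-dien-1-yl]-4,6-diethyl-3-{2-[(4-methoxybenzyl)oxy]ethyl}-1,2-dioxane | CC/C=C/[C@H](CC)C/C(=C/[C@]1(CC)C[C@@H](CC)[C@H](CCOCc2ccc(OC)cc2)OO1)CC | intermediate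
27 | 2-[(3S,4R,6S)-6-[(1E,4R,5E)-2,4-diethylocta-1,5-dien-1-yl]-4,6-diethyl-1,2-dioxan-3-yl]ethan-1-ol | CC/C=C/[C@H](CC)C/C(=C/[C@]1(CC)C[C@@H](CC)[C@H](CCO)OO1)CC | intermediate
28 | 2-[(3S,4R,6S)-6-[(1E,4R,5E)-2,4-diethylocta-1,5-dien-1-yl]-4,6-diethyl-1,2-dioxan-3-yl]acetaldehyde | CC/C=C/[C@H](CC)C/C(=C/[C@]1(CC)C[C@@H](CC)[C@H](CC=O)OO1)CC | intermediate
29 | 2-[(3S,4R,6S)-6-[(1E,4R,5E)-2,4-diethylocta-1,5-dien-1-yl]-4,6-diethyl-1,2-dioxan-3-yl]acetic acid | CC/C=C/[C@H](CC)C/C(=C/[C@]1(CC)C[C@@H](CC)[C@H](CC(=O)O)OO1)CC | target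

**Step count and risks**

Total step count: 19. Longest linear sequence: 13 steps (steps 7–19, from 1 and 11). The side-chain branch is 6 steps (1–6) and joins at step 17.

Steps most likely to fail:

1. Step 17 (proposed new method). The hindered vinylsilane may trap the tertiary peroxycarbenium ion too slowly, so that proton loss to a cyclic enol peroxide, O–O heterolysis with 1,2-shift (Criegee/Hock type) or protodesilylation of 10 takes over; facial selectivity at C6 or the alkene geometry could also erode. The fallback uses known chemistry only, sets out from ketone 18 and comes back at 26. Alkenyllithium 9 (from iodide 8 and t-BuLi) would be added to 18 in the presence of CeCl3 and the alkoxide methylated in the flask with MeOTf, to give the tertiary allylic methyl ether F1 as both C6 epimers. Bu4NF would give alcohol F2, MsCl/Et3N mesylate F3, 2-methoxyprop-2-yl hydroperoxide/CsOH·H2O the inverted peroxyketal F4, and PPTS/MeOH the hydroperoxide F5. BF3·OEt2 in CH2Cl2 at −78 °C would then ionize the tertiary allylic ether and the hydroperoxide would capture the cation at C6 (acid-mediated cyclization of a hydroperoxide onto a tertiary carbocation, the classical route to tetraalkyl-1,2-dioxanes). This should return 26 together with its C6 epimer, which would have to be separated by chromatography because C6 is no longer under stereoelectronic control.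

2. Step 15. E2 elimination toward C2 or C4 may outrun substitution at the β-branched secondary mesylate, and the ketal oxygen may participate. The fallback delivers the peroxide intramolecularly, sets out from mesylate 21 and comes back at 26. Perhydrolysis of the dioxolane (50% H2O2, Re2O7 cat., MeCN) would give the geminal dihydroperoxide F6. CsOH·H2O in DMF would close it by 6-exo-tet displacement of the mesylate with inversion at C3 to the 6-hydroperoxy-1,2-dioxane F7. F7 would be O-silylated and ionized with Me3SiOTf in the presence of 10 under the conditions of step 17, the silylperoxy group at C6 leaving. In this contingency the ring is closed at the C3–O bond, and only the C6–C7 bond formation and the C6 stereocontrol of step 17 are kept.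

3. Step 5. Carbometalation may be incomplete or not fully regioselective (β-hydride loss from ethylcopper, dimerization on iodinolysis), which would erode the geometric purity of the trisubstituted alkene that every later step depends on. The fallback sets out from alkyne 6 and comes back at iodide 8. BBr3 (CH2Cl2, −78 °C → rt) would add boron and bromine syn across the alkyne, and pinacol would give the bromoalkenylboronate F8 (bromine on the internal carbon, cis to boron). Negishi coupling with EtZnBr and Pd(t-Bu3P)2 would replace bromine by ethyl with retention to give boronate F9. NaOH followed by I2 would convert the C–B bond into the C–I bond with retention.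

**Further compounds**
F1 | step 17 | tertiary allylic methyl ether from 18 and 9 (both C6 epimers, C3 silyl ether) | CC/C=C/[C@H](CC)C/C(=C/C(CC)(OC)C[C@@H](CC)[C@@H](CCOCc1ccc(OC)cc1)O[Si](C)(C)C(C)(C)C)CC
F2 | step 17 | C3 alcohol from F1 | CC/C=C/[C@H](CC)C/C(=C/C(CC)(OC)C[C@@H](CC)[C@@H](CCOCc1ccc(OC)cc1)O)CC
F3 | step 17 | C3 methanesulfonate of F2 | CC/C=C/[C@H](CC)C/C(=C/C(CC)(OC)C[C@@H](CC)[C@@H](CCOCc1ccc(OC)cc1)OS(C)(=O)=O)CC
F4 | step 17 | C3-inverted (2-methoxypropan-2-yl) peroxide from F3 | CC/C=C/[C@H](CC)C/C(=C/C(CC)(OC)C[C@@H](CC)[C@H](CCOCc1ccc(OC)cc1)OOC(C)(C)OC)CC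
F5 | step 17 | C3 hydroperoxide from F4 | CC/C=C/[C@H](CC)C/C(=C/C(CC)(OC)C[C@@H](CC)[C@H](CCOCc1ccc(OC)cc1)OO)CC
F6 | step 15 | (3R,4R)-4-ethyl-6,6-dihydroperoxy-1-[(4-methoxybenzyl)oxy]octan-3-yl methanesulfonate | CCC(OO)(OO)C[C@@H](CC)[C@@H](CCOCc1ccc(OC)cc1)OS(C)(=O)=O
F7 | step 15 | (3S,4R)-4,6-diethyl-6-hydroperoxy-3-{2-[(4-methoxybenzyl)oxy]ethyl}-1,2-dioxane (both C6 epimers) | CCC1(OO)C[C@@H](CC)[C@H](CCOCc2ccc(OC)cc2)OO1
F8 | step 5 | 2-[(1Z,4R,5E)-2-bromo-4-ethylocta-1,5-dien-1-yl]-4,4,5,5-tetramethyl-1,3,2-dioxaborolane | CC/C=C/[C@H](CC)C/C(Br)=C/B1OC(C)(C)C(C)(C)O1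
F9 | step 5 | 2-[(1E,4R,5E)-2,4-diethylocta-1,5-dien-1-yl]-4,4,5,5-tetramethyl-1,3,2-dioxaborolane | CC/C=C/[C@H](CC)C/C(CC)=C/B1OC(C)(C)C(C)(C)O1
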